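**Plan**
- Retrosynthesis: the last cut is the C3–C3a bond of the dihydrobenzofuran. C3 carries exactly one exocyclic carbon (the CH2OH carbon) and is bonded to the arene carbon C3a, which is the signature of a 1,2-aryl shift. Putting that carbon back between C3 and C3a gives a (2R)-3-diazochroman-4-one (flavanone), whose six-membered pyranone ring contracts to the five-membered ring by Wolff rearrangement.
- Earlier cuts: the flavanone C2–aryl bond (aryl conjugate addition to a chromone), the chromone C2 carbon (amide acetal) and acetyl group, then the furofuran: both benzylic C–O bonds, the aldol C–C bond and the acyl-anion C–C bond, back to a menthyloxybutenolide, a dithiane and 5-bromovanillin.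
- Forward order of rings: butenolide template, open tetraol, both tetrahydrofuran rings of the furofuran, pyranone ring on the bromoguaiacyl ring, flavanone, contraction to the dihydrobenzofuran, reduction, desilylation.
- Stereochemistry: furofuran bridgeheads from the (5R)-menthyloxybutenolide (anti conjugate addition, anti aldol); benzylic furofuran carbons from kinetic exo ring closure; C2 from the chiral pyridine-oxazoline palladium catalyst; C3 (cis to the C2 aryl) from kinetic protonation of the ketene-derived ester enol on the face away from the C2 aryl.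

Key step: step 14

Remark: the SMILES defines the dihydrobenzofuran as 2S,3S, that is aryl and hydroxymethyl cis (the less stable arrangement), so the route sets C3 late and uses neither acid nor base afterwards.

Abbreviations: TIPS = triisopropylsilyl; Men = (1R,2S,5R)-2-isopropyl-5-methylcyclohexyl (l-menthyl); ArT = 3-methoxy-4-(TIPS-oxy)phenyl; FF = the group (1S,3aR,4S,6aR)-4-[3,5-dimethoxy-4-(TIPS-oxy)phenyl]tetrahydro-1H,3H-furo[3,4-c]furan-1-yl.

**Step 1**
Reactants: 1 syringaldehyde (4-hydroxy-3,5-dimethoxybenzaldehyde)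
Product: 2 3,5-dimethoxy-4-(triisopropylsilyloxy)benzaldehyde
Conditions: TIPSCl, imidazole, DMAP (cat.), DMF, 40 °C
Reagents that add atoms: triisopropylsilyl chloride, CC(C)[Si](Cl)(C(C)C)C(C)C
Why: O-silylation of the phenol (silyl ether formation) removes the acidic hydrogen before the organolithium step, and the hindered TIPS ether flanked by two methoxy groups is meant to last until the final fluoride step; no stereocentre is formed.

**Step 2**
Reactants: 2 3,5-dimethoxy-4-(triisopropylsilyloxy)benzaldehyde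
Product: 3 2-[3,5-dimethoxy-4-(triisopropylsilyloxy)phenyl]-1,3-dithiane
Conditions: HS(CH2)3SH, I2 (10 mol%), CH2Cl2, rt
Reagents that add atoms: propane-1,3-dithiol, SCCCS
Why: dithioacetalisation of the aryl aldehyde under mild iodine catalysis turns the formyl carbon into a Corey–Seebach acyl-anion equivalent; no stereocentre is formed.

**Step 3**
Reactants: 4 5-bromovanillin (3-bromo-4-hydroxy-5-methoxybenzaldehyde)
Product: 5 2-bromo-4-formyl-6-methoxyphenyl pivalate
Conditions: PivCl, Et3N, DMAP (cat.), CH2Cl2, 0 °C to rt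
Reagents that add atoms: pivaloyl chloride, CC(C)(C)C(Cl)=O
Why: O-acylation gives a hindered aryl ester that is inert to a lithium enolate at −78 °C but is cleaved by LiAlH4 in step 6, so the phenol needed for the chromone annulation is freed without a separate step; no stereocentre is formed.

**Step 4**
Reactants: 3 2-[3,5-dimethoxy-4-(triisopropylsilyloxy)phenyl]-1,3-dithiane; 6 (5R)-5-(Men-oxy)furan-2(5H)-one; 5 2-bromo-4-formyl-6-methoxyphenyl pivalate
Product: 9 (3S,4R,5R)-3-[(3-bromo-5-methoxy-4-pivaloyloxyphenyl)(hydroxy)methyl]-4-{2-[3,5-dimethoxy-4-(TIPS-oxy)phenyl]-1,3-dithian-2-yl}-5-(Men-oxy)dihydrofuran-2(3H)-one (both carbinol epimers), via lithiated dithiane 7 (not isolated), via lithium enolate 8 (not isolated)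
Conditions: n-BuLi, THF, −78 to −20 °C; then 6, −78 °C; then 5, −78 °C; AcOH quench at −78 °C
Reagents that add atoms: none
Why: tandem Michael addition–aldol reaction (conjugate addition of a Corey–Seebach dithiane anion to a γ-alkoxybutenolide, then trapping of the enolate by the aldehyde), in which the anion adds to C4 anti to the menthyloxy group at C5 and the enolate takes up the aldehyde at C3 anti to the new C4 substituent, fixing both future furofuran bridgeheads, while the carbinol carbon forms as an epimer mixture that converges in step 7.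

**Step 5**
Reactants: 9 the dithianyl aldol lactone of step 4
Product: 10 (3S,4R,5R)-3-[(3-bromo-5-methoxy-4-pivaloyloxyphenyl)(hydroxy)methyl]-4-[3,5-dimethoxy-4-(TIPS-oxy)benzoyl]-5-(Men-oxy)dihydrofuran-2(3H)-one (both carbinol epimers)
Conditions: MeI (excess), CaCO3, MeCN–H2O (4:1), 45 °C
Reagents that add atoms: water, O
Why: dithioacetal hydrolysis by S-methylation (sulfonium formation, then attack of water) under carbonate-buffered, non-oxidising conditions unveils the aryl ketone without touching the lactone acetal, the pivalate or the aryl bromide, and C4, now alpha to the ketone, already sits in its more stable all-trans arrangement.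

**Step 6**
Reactants: 10 the keto lactone of step 5
Product: 11 (2R,3R)-1-(3-bromo-4-hydroxy-5-methoxyphenyl)-4-[3,5-dimethoxy-4-(TIPS-oxy)phenyl]-2,3-bis(hydroxymethyl)butane-1,4-diol (epimers at C1 and C4)
Conditions: LiAlH4 (excess), THF, 0 °C to rt; H2O/NaOH work-up
Reagents that add atoms: none
Why: global hydride reduction takes the ketone to the carbinol, the lactone carbonyl and the acetal carbon (set free as an aldehyde when the lactone opens and menthoxide leaves) to the two primary alcohols, and the pivalate to the phenol, while the two CH stereocentres of step 4 are carried through unchanged and the two benzylic carbinols are epimer mixtures by design.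

**Step 7**
Reactants: 11 the pentaol of step 6
Product: 12 2-bromo-6-methoxy-4-FF-phenol
Conditions: (1S)-camphor-10-sulfonic acid (20 mol%), CH2Cl2–THF, 0 °C; NaHCO3 quench as soon as 11 is consumed
Reagents that add atoms: none
Why: acid-catalysed double cyclodehydration (SN1 etherification through para-oxygen-stabilised benzylic cations, the laboratory counterpart of the quinone-methide closure of furofuran lignans), in which each planar benzylic cation is captured by the primary hydroxyl four atoms away, the cis ring fusion is dictated by the two fixed CH centres, and each aryl group takes the exo position (trans to the adjacent ring-fusion bond) under kinetic control whatever the carbinol configuration, giving 1S,4S with the endo-aryl epimer as the expected minor by-product.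

**Step 8**
Reactants: 12 2-bromo-6-methoxy-4-FF-phenol
Product: 14 1-(2-hydroxy-3-methoxy-5-FF-phenyl)ethan-1-one, via enol ether 13 (not isolated)
Conditions: Bu3SnC(OEt)=CH2, PdCl2(PPh3)2 (5 mol%), toluene, 100 °C; then PPTS, acetone–H2O, rt
Reagents that add atoms: tributyl(1-ethoxyvinyl)stannane, CCCC[Sn](CCCC)(CCCC)C(=C)OCC; water, O
Why: Stille coupling of the aryl bromide with an acetyl-anion equivalent, followed by hydrolysis of the enol ether with a weak acid that does not ionise the benzylic ethers, gives the ortho-hydroxyacetophenone; no stereocentre is formed.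

**Step 9**
Reactants: 14 1-(2-hydroxy-3-methoxy-5-FF-phenyl)ethan-1-one
Product: 16 8-methoxy-6-FF-4H-chromen-4-one, via enaminone 15 (not isolated)
Conditions: Me2NCH(OMe)2, toluene, 90 °C; evaporate; AcOH, 60 °C
Reagents that add atoms: N,N-dimethylformamide dimethyl acetal, COC(OC)N(C)C
Why: enaminone formation at the acetyl methyl group and weak-acid-promoted addition of the phenol to the beta carbon with loss of dimethylamine (enaminone chromone synthesis, 6-endo addition–elimination) build the pyranone ring and tie the para oxygen into a vinylogous ester, which also stabilises the neighbouring benzylic ether; no stereocentre is formed.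

**Step 10**
Reactants: 17 4-bromo-2-methoxyphenol
Product: 18 (4-bromo-2-methoxyphenoxy)triisopropylsilane
Conditions: TIPSCl, imidazole, DMF, rt
Reagents that add atoms: triisopropylsilyl chloride, CC(C)[Si](Cl)(C(C)C)C(C)C
Why: phenol silylation masks the acidic hydrogen for the lithiation and keeps the later flavanone aryl group from opening the pyranone ring through a quinone methide; no stereocentre is formed.

**Step 11**
Reactants: 18 (4-bromo-2-methoxyphenoxy)triisopropylsilane
Product: 21 [3-methoxy-4-(triisopropylsilyloxy)phenyl]boronic acid, via aryllithium 19 (not isolated), via lithium borate 20 (not isolated)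
Conditions: n-BuLi, THF, −78 °C; B(OiPr)3, −78 °C to rt; aq. HCl to pH 5
Reagents that add atoms: triisopropyl borate, CC(C)OB(OC(C)C)OC(C)C; water, O
Why: bromine–lithium exchange, electrophilic borylation of the aryllithium and mild hydrolysis of the borate give the arylboronic acid; no stereocentre is formed.

**Step 12**
Reactants: 16 8-methoxy-6-FF-4H-chromen-4-one; 21 [3-methoxy-4-(triisopropylsilyloxy)phenyl]boronic acid
Product: 22 (2S)-8-methoxy-2-ArT-6-FF-chroman-4-one
Conditions: Pd(OCOCF3)2 (5 mol%), (R)-t-BuPyOx (6 mol%), NH4PF6 (30 mol%), H2O (5 equiv), ClCH2CH2Cl, 60 °C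
Reagents that add atoms: none
Why: asymmetric conjugate addition of an arylboronic acid to a chromone under divalent palladium/pyridine-oxazoline catalysis (Hayashi–Miyaura type) sets C2 by catalyst control, the aryl group being delivered to the Re face of C2; the R ligand is the enantiomer expected to do this by analogy with cyclic enones, its antipode is used if a model chromone shows the opposite sense, and a wrong-face product is a separable diastereomer because the furofuran is already enantiopure.

**Step 13**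
Reactants: 22 (2S)-8-methoxy-2-ArT-6-FF-chroman-4-one
Product: 25 (2R)-3-diazo-8-methoxy-2-ArT-6-FF-chroman-4-one, via lithium enolate 23 (not isolated), via trifluoroacetyl ketone 24 (not isolated)
Conditions: LiN(SiMe3)2, THF, −78 °C; CF3CO2CH2CF3, −78 °C; aq. HCl work-up; then MsN3, Et3N, H2O (1 equiv), MeCN, rt
Reagents that add atoms: methanesulfonyl azide, CS(=O)(=O)N=[N+]=[N-]
Why: detrifluoroacetylative diazo transfer (Regitz type), in which kinetic enolisation at C3 and C-trifluoroacetylation activate the ketone and the sulfonyl azide then transfers N2 to C3 with loss of the trifluoroacetyl group, leaves C2 spatially unchanged provided the enolate is acylated at −78 °C before it can open; the descriptor becomes R only because the diazo carbon now outranks the aryl group.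

**Step 14**
Reactants: 25 (2R)-3-diazo-8-methoxy-2-ArT-6-FF-chroman-4-one
Product: 27 methyl (2S,3R)-7-methoxy-2-ArT-5-FF-2,3-dihydrobenzofuran-3-carboxylate (cis), via ketene 26 (not isolated)
Conditions: hν (365 nm LED), degassed MeOH–THF (5:1), −40 °C; evaporate cold and use at once in step 15
Reagents that add atoms: methanol, CO
Why: Direct irradiation of the s-cis-locked cyclic alpha-diazo ketone expels N2 with 1,2-shift of the arene carbon C4a from the carbonyl carbon C4 to the diazo carbon C3 (Wolff rearrangement), so the six-membered pyranone ring contracts to the five-membered dihydrofuran ring and C4 leaves the ring as the ketene carbon of 26, which methanol captures as the methyl ester. The closest known reaction type is the photochemical Wolff ring contraction of benzo-fused cyclic 2-diazo ketones, such as 2-diazo-1-tetralone to indane-1-carboxylates. The five-membered ring is not closed by a cyclisation but arises by this 1,2-aryl migration (contraction by one carbon), and C2 is not involved and keeps the configuration set in step 12. The new stereocentre C3 is set when the planar ester enol formed from the ketene and methanol is protonated at C3 on the face opposite to the C2 aryl group, which places the ester cis to the aryl (2S,3R), the kinetic and less stable isomer. The step needs the migration to outrun carbene O–H insertion and 1,2-hydride shift to the flavone, which the fixed s-cis geometry and low-temperature direct photolysis are meant to secure, and it needs the cis ester not to epimerise, which the neutral, base-free medium secures.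

**Step 15**
Reactants: 27 methyl (2S,3R)-7-methoxy-2-ArT-5-FF-2,3-dihydrobenzofuran-3-carboxylate
Product: 28 [(2S,3S)-7-methoxy-2-ArT-5-FF-2,3-dihydrobenzofuran-3-yl]methanol
Conditions: i-Bu2AlH (3 equiv), CH2Cl2, −78 to −40 °C; aq. KNaC4H4O6 work-up
Reagents that add atoms: none
Why: ester-to-alcohol reduction with a non-basic, Lewis-acidic hydride at low temperature should outrun enolisation of the epimerisable alpha-aryl ester, so the cis relationship is kept, and after this step C3 no longer bears an acidic hydrogen (the descriptor changes to S only through the priority change from ester to CH2OH).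

**Step 16**
Reactants: 28 [(2S,3S)-7-methoxy-2-ArT-5-FF-2,3-dihydrobenzofuran-3-yl]methanol
Product: 29 4-{(2S,3S)-3-(hydroxymethyl)-5-[(1S,3aR,4S,6aR)-4-(4-hydroxy-3,5-dimethoxyphenyl)tetrahydro-1H,3H-furo[3,4-c]furan-1-yl]-7-methoxy-2,3-dihydrobenzofuran-2-yl}-2-methoxyphenol (CNP0126146.1)
Conditions: Bu4NF (2.4 equiv), AcOH (2.4 equiv), THF, 0 °C
Reagents that add atoms: none
Why: fluoride-induced cleavage of both aryl silyl ethers (desilylation), buffered with acetic acid so that no free phenoxide can open either para-oxygenated benzylic ether, releases the two phenols without touching any stereocentre.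

**Compound list**
1 | syringaldehyde | COc1cc(C=O)cc(OC)c1O | starting material
2 | 3,5-dimethoxy-4-(triisopropylsilyloxy)benzaldehyde | COc1cc(C=O)cc(OC)c1O[Si](C(C)C)(C(C)C)C(C)C | intermediate
3 | 2-[3,5-dimethoxy-4-(triisopropylsilyloxy)phenyl]-1,3-dithiane | COc1cc(C2SCCCS2)cc(OC)c1O[Si](C(C)C)(C(C)C)C(C)C | intermediate
4 | 5-bromovanillin | COc1cc(C=O)cc(Br)c1O | starting material
5 | 2-bromo-4-formyl-6-methoxyphenyl pivalate | COc1cc(C=O)cc(Br)c1OC(=O)C(C)(C)C | intermediate
6 | (5R)-5-[(1R,2S,5R)-menthyloxy]furan-2(5H)-one | O=C1C=C[C@H](O[C@@H]2C[C@H](C)CC[C@H]2C(C)C)O1 | starting material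
7 | 2-lithio-2-[3,5-dimethoxy-4-(triisopropylsilyloxy)phenyl]-1,3-dithiane | COc1cc(C2([Li])SCCCS2)cc(OC)c1O[Si](C(C)C)(C(C)C)C(C)C | intermediate
8 | lithium (4R,5R)-4-{2-[3,5-dimethoxy-4-(TIPS-oxy)phenyl]-1,3-dithian-2-yl}-5-(Men-oxy)-4,5-dihydrofuran-2-olate | [Li]OC1=C[C@@H](C2(SCCCS2)c2cc(OC)c(O[Si](C(C)C)(C(C)C)C(C)C)c(OC)c2)[C@H](O[C@@H]2C[C@H](C)CC[C@H]2C(C)C)O1 | intermediate
9 | (3S,4R,5R)-3-[(3-bromo-5-methoxy-4-pivaloyloxyphenyl)(hydroxy)methyl]-4-{2-[3,5-dimethoxy-4-(TIPS-oxy)phenyl]-1,3-dithian-2-yl}-5-(Men-oxy)dihydrofuran-2(3H)-one, carbinol epimers | O=C1O[C@@H](O[C@@H]2C[C@H](C)CC[C@H]2C(C)C)[C@H](C2(SCCCS2)c2cc(OC)c(O[Si](C(C)C)(C(C)C)C(C)C)c(OC)c2)[C@H]1C(O)c1cc(OC)c(OC(=O)C(C)(C)C)c(Br)c1 | intermediate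
10 | (3S,4R,5R)-3-[(3-bromo-5-methoxy-4-pivaloyloxyphenyl)(hydroxy)methyl]-4-[3,5-dimethoxy-4-(TIPS-oxy)benzoyl]-5-(Men-oxy)dihydrofuran-2(3H)-one, carbinol epimers | O=C1O[C@@H](O[C@@H]2C[C@H](C)CC[C@H]2C(C)C)[C@H](C(=O)c2cc(OC)c(O[Si](C(C)C)(C(C)C)C(C)C)c(OC)c2)[C@H]1C(O)c1cc(OC)c(OC(=O)C(C)(C)C)c(Br)c1 | intermediate
11 | (2R,3R)-1-(3-bromo-4-hydroxy-5-methoxyphenyl)-4-[3,5-dimethoxy-4-(TIPS-oxy)phenyl]-2,3-bis(hydroxymethyl)butane-1,4-diol, epimers at C1 and C4 | OC[C@H](C(O)c1cc(OC)c(O[Si](C(C)C)(C(C)C)C(C)C)c(OC)c1)[C@H](CO)C(O)c1cc(OC)c(O)c(Br)c1 | intermediate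
12 | 2-bromo-4-{(1S,3aR,4S,6aR)-4-[3,5-dimethoxy-4-(TIPS-oxy)phenyl]tetrahydro-1H,3H-furo[3,4-c]furan-1-yl}-6-methoxyphenol | COc1cc([C@H]2OC[C@H]3[C@@H]2CO[C@@H]3c2cc(OC)c(O[Si](C(C)C)(C(C)C)C(C)C)c(OC)c2)cc(Br)c1O | intermediate
13 | 2-(1-ethoxyvinyl)-6-methoxy-4-FF-phenol | CCOC(=C)c1cc([C@H]2OC[C@H]3[C@@H]2CO[C@@H]3c2cc(OC)c(O[Si](C(C)C)(C(C)C)C(C)C)c(OC)c2)cc(OC)c1O | intermediate
14 | 1-(2-hydroxy-3-methoxy-5-FF-phenyl)ethan-1-one | CC(=O)c1cc([C@H]2OC[C@H]3[C@@H]2CO[C@@H]3c2cc(OC)c(O[Si](C(C)C)(C(C)C)C(C)C)c(OC)c2)cc(OC)c1O | intermediate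
15 | (E)-3-(dimethylamino)-1-(2-hydroxy-3-methoxy-5-FF-phenyl)prop-2-en-1-one | CN(C)/C=C/C(=O)c1cc([C@H]2OC[C@H]3[C@@H]2CO[C@@H]3c2cc(OC)c(O[Si](C(C)C)(C(C)C)C(C)C)c(OC)c2)cc(OC)c1O | intermediate
16 | 8-methoxy-6-FF-4H-chromen-4-one | COc1cc([C@H]2OC[C@H]3[C@@H]2CO[C@@H]3c2cc(OC)c(O[Si](C(C)C)(C(C)C)C(C)C)c(OC)c2)cc2c(=O)ccoc12 | intermediate
17 | 4-bromo-2-methoxyphenol | COc1cc(Br)ccc1O | starting material
18 | (4-bromo-2-methoxyphenoxy)triisopropylsilane | COc1cc(Br)ccc1O[Si](C(C)C)(C(C)C)C(C)C | intermediate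
19 | [3-methoxy-4-(triisopropylsilyloxy)phenyl]lithium | COc1cc([Li])ccc1O[Si](C(C)C)(C(C)C)C(C)C | intermediate
20 | lithium triisopropoxy[3-methoxy-4-(triisopropylsilyloxy)phenyl]borate | [Li+].COc1cc([B-](OC(C)C)(OC(C)C)OC(C)C)ccc1O[Si](C(C)C)(C(C)C)C(C)C | intermediate
21 | [3-methoxy-4-(triisopropylsilyloxy)phenyl]boronic acid | COc1cc(B(O)O)ccc1O[Si](C(C)C)(C(C)C)C(C)C | intermediate
22 | (2S)-8-methoxy-2-ArT-6-FF-chroman-4-one | COc1cc([C@H]2Oc3c(OC)cc([C@H]4OC[C@H]5[C@@H]4CO[C@@H]5c4cc(OC)c(O[Si](C(C)C)(C(C)C)C(C)C)c(OC)c4)cc3C(=O)C2)ccc1O[Si](C(C)C)(C(C)C)C(C)C | intermediate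
23 | lithium (2S)-8-methoxy-2-ArT-6-FF-2H-chromen-4-olate | COc1cc([C@H]2Oc3c(OC)cc([C@H]4OC[C@H]5[C@@H]4CO[C@@H]5c4cc(OC)c(O[Si](C(C)C)(C(C)C)C(C)C)c(OC)c4)cc3C(O[Li])=C2)ccc1O[Si](C(C)C)(C(C)C)C(C)C | intermediate
24 | (2S)-8-methoxy-2-ArT-6-FF-3-(trifluoroacetyl)chroman-4-one, C3 epimers | COc1cc([C@H]2Oc3c(OC)cc([C@H]4OC[C@H]5[C@@H]4CO[C@@H]5c4cc(OC)c(O[Si](C(C)C)(C(C)C)C(C)C)c(OC)c4)cc3C(=O)C2C(=O)C(F)(F)F)ccc1O[Si](C(C)C)(C(C)C)C(C)C | intermediate
25 | (2R)-3-diazo-8-methoxy-2-ArT-6-FF-chroman-4-one | COc1cc([C@H]2Oc3c(OC)cc([C@H]4OC[C@H]5[C@@H]4CO[C@@H]5c4cc(OC)c(O[Si](C(C)C)(C(C)C)C(C)C)c(OC)c4)cc3C(=O)C2=[N+]=[N-])ccc1O[Si](C(C)C)(C(C)C)C(C)C | intermediate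
26 | (2R)-7-methoxy-2-ArT-5-FF-3-(oxomethylidene)-2,3-dihydrobenzofuran (ketene) | COc1cc([C@H]2Oc3c(OC)cc([C@H]4OC[C@H]5[C@@H]4CO[C@@H]5c4cc(OC)c(O[Si](C(C)C)(C(C)C)C(C)C)c(OC)c4)cc3C2=C=O)ccc1O[Si](C(C)C)(C(C)C)C(C)C | intermediate
27 | methyl (2S,3R)-7-methoxy-2-ArT-5-FF-2,3-dihydrobenzofuran-3-carboxylate (cis) | COc1cc([C@H]2Oc3c(OC)cc([C@H]4OC[C@H]5[C@@H]4CO[C@@H]5c4cc(OC)c(O[Si](C(C)C)(C(C)C)C(C)C)c(OC)c4)cc3[C@H]2C(=O)OC)ccc1O[Si](C(C)C)(C(C)C)C(C)C | intermediate
28 | [(2S,3S)-7-methoxy-2-ArT-5-FF-2,3-dihydrobenzofuran-3-yl]methanol | COc1cc([C@H]2Oc3c(OC)cc([C@H]4OC[C@H]5[C@@H]4CO[C@@H]5c4cc(OC)c(O[Si](C(C)C)(C(C)C)C(C)C)c(OC)c4)cc3[C@H]2CO)ccc1O[Si](C(C)C)(C(C)C)C(C)C | intermediate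
29 | 4-{(2S,3S)-3-(hydroxymethyl)-5-[(1S,3aR,4S,6aR)-4-(4-hydroxy-3,5-dimethoxyphenyl)tetrahydro-1H,3H-furo[3,4-c]furan-1-yl]-7-methoxy-2,3-dihydrobenzofuran-2-yl}-2-methoxyphenol | COc1cc([C@H]2Oc3c(OC)cc([C@H]4OC[C@H]5[C@@H]4CO[C@@H]5c4cc(OC)c(O)c(OC)c4)cc3[C@H]2CO)ccc1O | target

**Count and risks**
Total steps: 16. Longest linear sequence: 13 steps (1, 2, 4 to 9, 12 to 16).

Most likely to fail, step 14: the carbene manifold may compete with the 1,2-aryl shift (O–H insertion of methanol, hydride shift to the flavone), or protonation of the ester enol may lose its facial bias so that the trans ester forms beside the cis ester. The fallback uses known chemistry without ring contraction, sets out from 12 and comes back at 27. Phenol 12 is etherified under Mitsunobu conditions (PPh3, DIAD, THF) with [3-methoxy-4-(triisopropylsilyloxy)phenyl]methanol F1, made from commercial vanillyl alcohol by silylation of its phenoxide (NaH, TIPSCl), to give the aryl benzyl ether F2. Palladium-catalysed coupling of the aryl bromide with the Reformatsky reagent BrZnCH2CO2Me (Pd(dba)2, XPhos, THF) gives the methyl arylacetate F3, and Regitz diazo transfer (4-acetamidobenzenesulfonyl azide, DBU, MeCN) gives the aryldiazoacetate F4. Intramolecular carbenoid C–H insertion into the benzylic ether CH2, catalysed by dirhodium tetrakis[N-phthaloyl-(R)-tert-leucinate], Rh2(R-PTTL)4, or its enantiomer (chosen to give 2S,3R), should close the dihydrofuran ring as the cis ester 27, cis selectivity being the usual outcome of this insertion type.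

Second, step 13: the lithium enolate or the trifluoroacetyl diketonate may open by retro-oxa-Michael elimination of the phenoxide to a chalcone and close again, which erodes the C2 configuration. The fallback avoids any C3 enolate, sets out from 22 and comes back at 25. Acid-promoted alpha-nitrosation (isopentyl nitrite, Me3SiCl, CH2Cl2, −20 °C) gives (2R)-3-(hydroxyimino)-8-methoxy-2-ArT-6-FF-chroman-4-one F5. The Forster reaction with chloramine (aq. NH3, NaOCl, THF, 0 °C) then converts the alpha-oximino ketone into the diazo ketone 25.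

Third, step 12: protodeboronation of the electron-rich boronic acid may outpace aryl transfer, or facial discrimination at C2 of the heavily substituted chromone may be incomplete. The fallback builds the flavanone from a chalcone, sets out from 14 and comes back at 22. Claisen–Schmidt condensation of 14 (Ba(OH)2, MeOH, rt, chosen to spare the aryl silyl ethers) with 3-methoxy-4-(triisopropylsilyloxy)benzaldehyde F6, made from vanillin with TIPSCl and imidazole, gives the 2'-hydroxychalcone (E)-1-(2-hydroxy-3-methoxy-5-FF-phenyl)-3-ArT-prop-2-en-1-one F7. Asymmetric intramolecular oxa-Michael addition catalysed by a quinidine- or quinine-derived bifunctional thiourea (one of the two, selected for the 2S product) should then give 22; the C2 epimer is a diastereomer and can be separated.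

**Further compounds**
F1 | step 14 | [3-methoxy-4-(triisopropylsilyloxy)phenyl]methanol | COc1cc(CO)ccc1O[Si](C(C)C)(C(C)C)C(C)C
F2 | step 14 | 1-bromo-3-methoxy-5-FF-2-{[3-methoxy-4-(triisopropylsilyloxy)benzyl]oxy}benzene | COc1cc([C@H]2OC[C@H]3[C@@H]2CO[C@@H]3c2cc(OC)c(O[Si](C(C)C)(C(C)C)C(C)C)c(OC)c2)cc(Br)c1OCc1ccc(O[Si](C(C)C)(C(C)C)C(C)C)c(OC)c1
F3 | step 14 | methyl 2-(3-methoxy-5-FF-2-{[3-methoxy-4-(triisopropylsilyloxy)benzyl]oxy}phenyl)acetate | COC(=O)Cc1cc([C@H]2OC[C@H]3[C@@H]2CO[C@@H]3c2cc(OC)c(O[Si](C(C)C)(C(C)C)C(C)C)c(OC)c2)cc(OC)c1OCc1ccc(O[Si](C(C)C)(C(C)C)C(C)C)c(OC)c1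
F4 | step 14 | methyl 2-diazo-2-(3-methoxy-5-FF-2-{[3-methoxy-4-(triisopropylsilyloxy)benzyl]oxy}phenyl)acetate | COC(=O)C(=[N+]=[N-])c1cc([C@H]2OC[C@H]3[C@@H]2CO[C@@H]3c2cc(OC)c(O[Si](C(C)C)(C(C)C)C(C)C)c(OC)c2)cc(OC)c1OCc1ccc(O[Si](C(C)C)(C(C)C)C(C)C)c(OC)c1
F5 | step 13 | (2R)-3-(hydroxyimino)-8-methoxy-2-ArT-6-FF-chroman-4-one | COc1cc([C@H]2Oc3c(OC)cc([C@H]4OC[C@H]5[C@@H]4CO[C@@H]5c4cc(OC)c(O[Si](C(C)C)(C(C)C)C(C)C)c(OC)c4)cc3C(=O)C2=NO)ccc1O[Si](C(C)C)(C(C)C)C(C)C
F6 | step 12 | 3-methoxy-4-(triisopropylsilyloxy)benzaldehyde | COc1cc(C=O)ccc1O[Si](C(C)C)(C(C)C)C(C)C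
F7 | step 12 | (E)-1-(2-hydroxy-3-methoxy-5-FF-phenyl)-3-ArT-prop-2-en-1-one | COc1cc(/C=C/C(=O)c2cc([C@H]3OC[C@H]4[C@@H]3CO[C@@H]4c3cc(OC)c(O[Si](C(C)C)(C(C)C)C(C)C)c(OC)c3)cc(OC)c2O)ccc1O[Si](C(C)C)(C(C)C)C(C)C
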